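**Retrosynthetic overview**

1. Target ⇐ one-pot desilylation/saponification ⇐ (10′R)-alcohol ⇐ CBS reduction of a 14-membered α-aryloxy ketone.
2. Key disconnection C7′–C8′: the macrocyclic ketone opens to a seco cyclopropanol/(Z)-alkenyl iodide. The cyclopropanol serves as a ketone homoenolate (β-acyl carbanion), so the bond joins an enone β-carbon and an alkenyl-halide carbon, both natively electrophilic, and carries the 6′Z geometry in unchanged.
3. Seco compound ⇐ E-selective cross-metathesis of an ortho-allyl aryloxy-cyclopropanol with an α-methylene ester that bears the (Z)-alkenyl iodide.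
4. Cyclopropanol ⇐ Kulinkovich reaction of an aryloxyisobutyrate ⇐ phenol O-alkylation ⇐ 2-allylhydroquinone ⇐ benzoquinone; iodide ⇐ α-iodo Wittig olefination ⇐ Claisen rearrangement.
5. Ring order: arene from the quinone (step 1), a temporary cyclopropane (step 4), then the only new ring, the 14-membered ether macrocycle, closed in step 8 as the cyclopropane opens.

Assumption: side-chain locants run from the benzylic CH2 (C1′) to the ether carbon CMe2–O (C11′); read from the SMILES, the target is 10′R, 2′E (CO2H trans to CH2Ar) and 6′Z.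

**Route**

Step 1
Reactants: 1 1,4-benzoquinone; 2 allyltributylstannane
Product: 3 2-allylbenzene-1,4-diol
Conditions: BF3·OEt2 (2 equiv), CH2Cl2, −78 → 0 °C; aq. KF work-up
Reagents that add atoms: none
Why: Lewis-acid-promoted allylstannane addition to the quinone (Hosomi–Sakurai-type quinone allylation: 1,2-addition, allyl shift, enolisation) gives the re-aromatised mono-allyl hydroquinone, and the symmetry of 1 allows only one regioisomer.

Step 2
Reactants: 3 2-allylbenzene-1,4-diol
Product: 4 2-allyl-4-[(triisopropylsilyl)oxy]phenol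
Conditions: TIPSCl (1.05 equiv), imidazole, DMF, 0 °C
Reagents that add atoms: triisopropylsilyl chloride, CC(C)[Si](Cl)(C(C)C)C(C)C
Why: Regioselective phenol silylation, in which the bulky silyl chloride reacts at the unhindered 4-OH rather than the 1-OH flanked by the allyl group (minor isomer removed by chromatography).

Step 3
Reactants: 4 2-allyl-4-[(triisopropylsilyl)oxy]phenol; 5 ethyl 2-bromo-2-methylpropanoate
Product: 6 ethyl 2-{2-allyl-4-[(triisopropylsilyl)oxy]phenoxy}-2-methylpropanoate
Conditions: Cs2CO3 (2 equiv), 5 (2.5 equiv), MeCN, 60 °C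
Reagents that add atoms: none
Why: Williamson-type O-alkylation of the phenoxide with the carbonyl-activated tertiary α-bromo ester (the standard aryloxyisobutyrate synthesis) installs C11′ and the tertiary aryl ether without carbocation chemistry.

Step 4
Reactants: 6 ethyl 2-{2-allyl-4-[(triisopropylsilyl)oxy]phenoxy}-2-methylpropanoate
Product: 7 1-(2-{2-allyl-4-[(triisopropylsilyl)oxy]phenoxy}propan-2-yl)cyclopropan-1-ol
Conditions: Ti(OiPr)4 (0.3 equiv), EtMgBr (2.6 equiv, slow addition), THF/Et2O, 0 °C → rt; aq. NH4Cl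
Reagents that add atoms: ethylmagnesium bromide, CC[Mg]Br
Why: Kulinkovich cyclopropanation, in which the titanacyclopropane formed from two EtMgBr adds twice to the ester carbonyl and gives a storable ketone-homoenolate precursor whose two CH2 groups become C8′ and C9′; the aryl silyl ether is inert and the remote allyl group should be tolerated with EtMgBr.

Step 5
Reactants: 8 methyl 2-(hydroxymethyl)acrylate
Product: 10 methyl 2-methylene-5-oxopentanoate, via allyl vinyl ether 9 (not isolated)
Conditions: n-butyl vinyl ether (10 equiv), Pd(OCOCF3)2 (2 mol %), 4,7-diphenyl-1,10-phenanthroline (2 mol %), Et3N (cat.), 75 °C; evaporate; xylene, BHT, 140 °C (sealed)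
Reagents that add atoms: n-butyl vinyl ether, C=COCCCC
Why: Pd(II)-catalysed transfer vinylation gives the allyl vinyl ether, and its Claisen [3,3] rearrangement delivers the γ,δ-unsaturated aldehyde with the α-methylene ester regenerated.

Step 6
Reactants: 10 methyl 2-methylene-5-oxopentanoate
Product: 11 methyl (Z)-6-iodo-2-methylenehept-5-enoate
Conditions: EtPPh3I, n-BuLi, THF, 0 °C; I2, −78 °C; NaHMDS, −20 °C; then 10, −78 → −20 °C
Reagents that add atoms: ethyltriphenylphosphonium iodide, CC[P+](c1ccccc1)(c1ccccc1)c1ccccc1.[I-]; iodine, II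
Why: Stork–Zhao-type Wittig olefination with the α-iodo ylide is kinetically Z-selective (typically ≥10:1), placing iodine cis to the chain so that the later coupling gives 6′Z; at −78 °C the aldehyde should react faster than the acrylate.

Step 7
Reactants: 7 1-(2-{2-allyl-4-[(triisopropylsilyl)oxy]phenoxy}propan-2-yl)cyclopropan-1-ol; 11 methyl (Z)-6-iodo-2-methylenehept-5-enoate
Product: 12 methyl (2E,5Z)-2-[2-(2-{[2-(1-hydroxycyclopropyl)propan-2-yl]oxy}-5-[(triisopropylsilyl)oxy]phenyl)ethylidene]-6-iodohept-5-enoate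
Conditions: Hoveyda–Grubbs II (7.5 mol %), 11 (2.5 equiv), 1,4-benzoquinone (10 mol %), CH2Cl2, 40 °C
Reagents that add atoms: none
Why: Olefin cross-metathesis of a type-I allylarene with a 2-substituted acrylate gives the trisubstituted enoate with the ester trans to CH2Ar (2′E, the preferred isomer for methacrylate-type partners), while the hindered trisubstituted alkenyl iodide is inert to Ru.

Step 8
Reactants: 12 methyl (2E,5Z)-2-[2-(2-{[2-(1-hydroxycyclopropyl)propan-2-yl]oxy}-5-[(triisopropylsilyl)oxy]phenyl)ethylidene]-6-iodohept-5-enoate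
Product: 13 macrocyclic ketone (10′-oxo analogue of the target as its methyl ester and aryl TIPS ether; 14-membered ring, 2′E,6′Z)
Conditions: Pd(OAc)2 (15 mol %), XPhos (30 mol %), Cs2CO3 (3 equiv), toluene, 60–70 °C, syringe-pump addition of 12 (final 2 mM)
Reagents that add atoms: none
Why: Proposed new method: Pd(0) adds oxidatively to the (Z)-alkenyl iodide with retention, the caesium cyclopropoxide displaces iodide on Pd, strain-driven β-carbon elimination of the less substituted ring bond gives the Pd(II) ketone homoenolate (Pd–C8′H2–C9′H2–C10′=O), and C(sp2)–C(sp3) reductive elimination forges C7′–C8′ and closes the 14-membered ring with the 6′Z geometry retained; the closest known chemistry is the intermolecular Pd-catalysed ring-opening cross-coupling of cyclopropanols with aryl halides, the Pd-catalysed alkenylation of zinc homoenolates and macrocyclising B-alkyl Suzuki couplings, the new elements being an alkenyl iodide partner and the macrocyclising mode.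

Step 9
Reactants: 13 macrocyclic ketone
Product: 14 macrocyclic (10′R)-alcohol (methyl ester, aryl TIPS ether)
Conditions: (S)-2-methyl-CBS-oxazaborolidine (0.5 equiv), catecholborane (2 equiv), toluene, −60 → −30 °C; MeOH, aq. NaHCO3
Reagents that add atoms: none
Why: Corey–Bakshi–Shibata reduction, in which the ketone binds the catalyst with the tertiary CMe2(OAr) group as the large substituent and hydride is delivered to the face that gives the (R)-carbinol (same sense as pinacolone or acetophenone with the (S)-catalyst), while catecholborane spares the olefins and the ester.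

Step 10
Reactants: 14 macrocyclic (10′R)-alcohol
Product: 16 target, via phenol methyl ester 15 (not isolated)
Conditions: TBAF (1.2 equiv), THF, 0 °C; then LiOH·H2O (8 equiv), THF/MeOH/H2O, 45 °C, degassed; 1 M HCl to pH 3
Reagents that add atoms: lithium hydroxide, [Li+].[OH-]
Why: Fluoride cleaves the aryl silyl ether and hydroxide saponifies the hindered methyl enoate (BAc2) in one flask, neither touching the stereocentre, the olefin geometries or the tertiary aryl ether.

**Compound list**

1 | 1,4-benzoquinone | O=C1C=CC(=O)C=C1 | starting material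
2 | allyltributylstannane | C=CC[Sn](CCCC)(CCCC)CCCC | starting material
3 | 2-allylbenzene-1,4-diol | C=CCc1cc(O)ccc1O | intermediate
4 | 2-allyl-4-[(triisopropylsilyl)oxy]phenol | C=CCc1cc(O[Si](C(C)C)(C(C)C)C(C)C)ccc1O | intermediate
5 | ethyl 2-bromo-2-methylpropanoate | CCOC(=O)C(C)(C)Br | starting material
6 | ethyl 2-{2-allyl-4-[(triisopropylsilyl)oxy]phenoxy}-2-methylpropanoate | C=CCc1cc(O[Si](C(C)C)(C(C)C)C(C)C)ccc1OC(C)(C)C(=O)OCC | intermediate
7 | 1-(2-{2-allyl-4-[(triisopropylsilyl)oxy]phenoxy}propan-2-yl)cyclopropan-1-ol | C=CCc1cc(O[Si](C(C)C)(C(C)C)C(C)C)ccc1OC(C)(C)C1(O)CC1 | intermediate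
8 | methyl 2-(hydroxymethyl)acrylate | C=C(CO)C(=O)OC | starting material
9 | methyl 2-[(vinyloxy)methyl]acrylate (allyl vinyl ether, not isolated) | C=COCC(=C)C(=O)OC | intermediate
10 | methyl 2-methylene-5-oxopentanoate | O=CCCC(=C)C(=O)OC | intermediate
11 | methyl (Z)-6-iodo-2-methylenehept-5-enoate | C/C(I)=C/CCC(=C)C(=O)OC | intermediate
12 | methyl (2E,5Z)-2-[2-(2-{[2-(1-hydroxycyclopropyl)propan-2-yl]oxy}-5-[(triisopropylsilyl)oxy]phenyl)ethylidene]-6-iodohept-5-enoate | C/C(I)=C/CC/C(C(=O)OC)=C\Cc1cc(O[Si](C(C)C)(C(C)C)C(C)C)ccc1OC(C)(C)C1(O)CC1 | intermediate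
13 | macrocyclic ketone (10′-oxo, methyl ester, aryl TIPS ether; 2′E,6′Z) | C/C1=C/CC/C(C(=O)OC)=C\Cc2cc(O[Si](C(C)C)(C(C)C)C(C)C)ccc2OC(C)(C)C(=O)CC1 | intermediate
14 | macrocyclic (10′R)-alcohol (methyl ester, aryl TIPS ether) | C/C1=C/CC/C(C(=O)OC)=C\Cc2cc(O[Si](C(C)C)(C(C)C)C(C)C)ccc2OC(C)(C)[C@H](O)CC1 | intermediate
15 | phenol methyl ester (not isolated) | C/C1=C/CC/C(C(=O)OC)=C\Cc2cc(O)ccc2OC(C)(C)[C@H](O)CC1 | intermediate
16 | target | C/C1=C/CC/C(C(=O)O)=C\Cc2cc(O)ccc2OC(C)(C)[C@H](O)CC1 | target

**Totals**

Total step count: 10. Longest linear sequence: 8 (steps 1–4 and 7–10); steps 5–6 make the side fragment 11.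

**Three steps most likely to fail**

Step 8 (macrocyclising homoenolate alkenylation). The alkenyl–Pd intermediate sits 1,5 to the enoate and could undergo intramolecular Heck cyclisation; the Pd homoenolate could lose β-hydride to give the vinyl ketone; oligomers could form. The fallback sets out from 7 (with 11) and comes back at 13. The same ring-opening alkenylation is run intermolecularly at 0.2 M (Pd(OAc)2/XPhos, Cs2CO3, toluene, 60 °C), where alkoxide capture is no longer a slow macrocyclic event, to give methyl (5Z)-10-{2-allyl-4-[(triisopropylsilyl)oxy]phenoxy}-6,10-dimethyl-2-methylidene-9-oxoundec-5-enoate F1. Ring-closing metathesis of F1 (Hoveyda–Grubbs II, toluene, 80 °C, 2 mM) then forms C2′=C3′ and gives 13. The price is that the enoate geometry is no longer guaranteed and isomers may need separation.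

Step 7 (cross-metathesis). A hindered 2-substituted acrylate and an allylarene prone to isomerisation may give low conversion. The fallback sets out from 7 and comes back at 12, replacing metathesis by carbonyl condensation. Lemieux–Johnson cleavage of the allyl group (OsO4 cat., NaIO4, 2,6-lutidine, dioxane/H2O) gives 2-(2-{[2-(1-hydroxycyclopropyl)propan-2-yl]oxy}-5-[(triisopropylsilyl)oxy]phenyl)acetaldehyde F2. Methyl (Z)-6-iodohept-5-enoate F3, made from commercial methyl 5-oxopentanoate by the step 6 protocol, is converted to its lithium enolate (LDA, THF, −78 °C, 2.2 equiv) and added to F2. This gives the β-hydroxy ester methyl (5Z)-2-[1-hydroxy-2-(2-{[2-(1-hydroxycyclopropyl)propan-2-yl]oxy}-5-[(triisopropylsilyl)oxy]phenyl)ethyl]-6-iodohept-5-enoate F4 as a diastereomer mixture. One-flask treatment with MsCl/Et3N at −20 °C and then DBU eliminates through the secondary methanesulfonate of F4 F5 to the thermodynamically favoured 2E enoate 12.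

Step 6 (α-iodo Wittig olefination). The ylide or the amide base may attack the α-methylene ester, and yields of this reaction are often modest. The fallback sets out from 10 and comes back at 13. Dibromo-olefination of 10 (CBr4, PPh3, CH2Cl2, 0 °C) gives methyl 6,6-dibromo-2-methylidenehex-5-enoate F6. Trans-selective Pd-catalysed monomethylation (Me2Zn, Pd(DPEphos)Cl2, THF, 0 °C) replaces the bromide trans to the chain and leaves methyl (Z)-6-bromo-2-methylidenehept-5-enoate F7. F7 takes the place of 11 in step 7 to give methyl (2E,5Z)-6-bromo-2-[2-(2-{[2-(1-hydroxycyclopropyl)propan-2-yl]oxy}-5-[(triisopropylsilyl)oxy]phenyl)ethylidene]hept-5-enoate F8, which is cyclised under the step 8 conditions (80 °C) to 13.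

**Further compounds**

F1 | step 8 | methyl (5Z)-10-{2-allyl-4-[(triisopropylsilyl)oxy]phenoxy}-6,10-dimethyl-2-methylidene-9-oxoundec-5-enoate | C=CCc1cc(O[Si](C(C)C)(C(C)C)C(C)C)ccc1OC(C)(C)C(=O)CC/C(C)=C\CCC(=C)C(=O)OC
F2 | step 7 | 2-(2-{[2-(1-hydroxycyclopropyl)propan-2-yl]oxy}-5-[(triisopropylsilyl)oxy]phenyl)acetaldehyde | O=CCc1cc(O[Si](C(C)C)(C(C)C)C(C)C)ccc1OC(C)(C)C1(O)CC1
F3 | step 7 | methyl (Z)-6-iodohept-5-enoate | C/C(I)=C/CCCC(=O)OC
F4 | step 7 | methyl (5Z)-2-[1-hydroxy-2-(2-{[2-(1-hydroxycyclopropyl)propan-2-yl]oxy}-5-[(triisopropylsilyl)oxy]phenyl)ethyl]-6-iodohept-5-enoate (diastereomer mixture) | C/C(I)=C/CCC(C(=O)OC)C(O)Cc1cc(O[Si](C(C)C)(C(C)C)C(C)C)ccc1OC(C)(C)C1(O)CC1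
F5 | step 7 | secondary methanesulfonate of F4 (not isolated) | C/C(I)=C/CCC(C(=O)OC)C(OS(C)(=O)=O)Cc1cc(O[Si](C(C)C)(C(C)C)C(C)C)ccc1OC(C)(C)C1(O)CC1
F6 | step 6 | methyl 6,6-dibromo-2-methylidenehex-5-enoate | C=C(CCC=C(Br)Br)C(=O)OC
F7 | step 6 | methyl (Z)-6-bromo-2-methylidenehept-5-enoate | C/C(Br)=C/CCC(=C)C(=O)OC
F8 | step 6 | methyl (2E,5Z)-6-bromo-2-[2-(2-{[2-(1-hydroxycyclopropyl)propan-2-yl]oxy}-5-[(triisopropylsilyl)oxy]phenyl)ethylidene]hept-5-enoate | C/C(Br)=C/CC/C(C(=O)OC)=C\Cc1cc(O[Si](C(C)C)(C(C)C)C(C)C)ccc1OC(C)(C)C1(O)CC1
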